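**Plan**

- Retrosynthesis: the benzyl ether on the ring A C3 oxygen is removed and both carboxyls are taken back to CH2OSi groups. Ring B is then cut at C6'–C1', C2'–C3' and C5'–C6', giving a ring A aryl alkynyl ether and 3-methylcyclobut-2-en-1-one.
- Enabling feature: ring B (C1' CO2H, C2' O-aryl, C3' H, C4' CH3, C5' H, C6' OH) is a phenol with a carbon substituent ortho, an ether oxygen next to that, and a methyl para to the carbon substituent. This is the pattern a vinylketene (C3'–C6') and an ynol ether (C1', C2') deliver, and the ring A oxygen arrives on an sp carbon, so the hindered diaryl ether is never made by coupling.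
- Forward, ring A (C1 CO2H, C2 O, C3 OH, C4 Cl, C5 OCH3): 3-chloro-2,4-dihydroxybenzaldehyde is O-methylated, O-benzylated, converted to the phenol by Baeyer–Villiger oxidation, ortho-formylated, reduced and silylated. The phenol is then taken through the dichlorovinyl ether and the lithium aryloxyacetylide to the hydroxymethylated, silylated alkyne.
- The cyclobutenone comes from propyne and dichloroketene. The benzannulation closes ring B (the only ring formed), followed by desilylation, two-stage oxidation and debenzylation.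
- Stereochemistry: the target has no stereocentre and no stereogenic double bond, so nothing has to be controlled.

Key step: step 12

Remark: 3-chloro-2,4-dihydroxybenzaldehyde is taken as a catalogue compound (the C3 chloride sits between the two oxygens that become the ring A C3 OH and C5 OCH3).

**Route**

Step 1
Reactants: 1 3-chloro-2,4-dihydroxybenzaldehyde
Product: 2 3-chloro-2-hydroxy-4-methoxybenzaldehyde
Conditions: MeI (1.05 equiv), Li2CO3, DMF, 40 °C
Reagents that add atoms: iodomethane, CI
Why: Williamson O-methylation should occur at the 4-OH, which is para to the formyl group and more acidic and nucleophilic than the 2-OH held in a hydrogen bond to the aldehyde.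

Step 2
Reactants: 2 3-chloro-2-hydroxy-4-methoxybenzaldehyde
Product: 3 2-(benzyloxy)-3-chloro-4-methoxybenzaldehyde
Conditions: BnBr, K2CO3, DMF, 60 °C
Reagents that add atoms: benzyl bromide, BrCc1ccccc1
Why: With the 4-oxygen capped, the remaining chelated phenol should undergo Williamson benzylation under slightly more forcing carbonate conditions.

Step 3
Reactants: 3 2-(benzyloxy)-3-chloro-4-methoxybenzaldehyde
Product: 5 2-(benzyloxy)-3-chloro-4-methoxyphenol, via aryl formate 4 (not isolated)
Conditions: mCPBA, CH2Cl2, rt; then K2CO3 (cat.), MeOH, rt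
Reagents that add atoms: 3-chloroperoxybenzoic acid, OOC(=O)c1cccc(Cl)c1
Why: In this Baeyer–Villiger (Dakin-type) oxidation the electron-rich 2,4-dialkoxyaryl group should migrate in preference to hydride, and mild methanolysis of the resulting formate should release the phenol.

Step 4
Reactants: 5 2-(benzyloxy)-3-chloro-4-methoxyphenol
Product: 6 3-(benzyloxy)-4-chloro-2-hydroxy-5-methoxybenzaldehyde
Conditions: (CH2O)n, MgCl2, Et3N, MeCN, reflux
Reagents that add atoms: formaldehyde (as paraformaldehyde), C=O
Why: The magnesium phenoxide-directed ortho-formylation (Casnati–Skattebøl reaction) delivers the formyl group only ortho to the phenol, and the single free ortho carbon is the future C1 of ring A.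

Step 5
Reactants: 6 3-(benzyloxy)-4-chloro-2-hydroxy-5-methoxybenzaldehyde
Product: 7 2-(benzyloxy)-3-chloro-6-(hydroxymethyl)-4-methoxyphenol
Conditions: NaBH4, MeOH, 0 °C
Reagents that add atoms: none
Why: Borohydride reduction of the aryl aldehyde to the benzylic alcohol is chemoselective and should leave the aryl chloride and the ethers untouched.

Step 6
Reactants: 7 2-(benzyloxy)-3-chloro-6-(hydroxymethyl)-4-methoxyphenol
Product: 8 2-(benzyloxy)-6-({[tert-butyl(dimethyl)silyl]oxy}methyl)-3-chloro-4-methoxyphenol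
Conditions: TBSCl (1.05 equiv), imidazole, CH2Cl2, 0 °C
Reagents that add atoms: tert-butyldimethylsilyl chloride, CC(C)(C)[Si](C)(C)Cl
Why: Chemoselective silylation is expected because, under neutral imidazole conditions, the primary benzylic hydroxyl reacts much faster than the phenol flanked by two ortho substituents.

Step 7
Reactants: 8 2-(benzyloxy)-6-({[tert-butyl(dimethyl)silyl]oxy}methyl)-3-chloro-4-methoxyphenol; 9 trichloroethylene
Product: 10 {[3-(benzyloxy)-4-chloro-2-{[(E)-1,2-dichloroethenyl]oxy}-5-methoxyphenyl]methoxy}(tert-butyl)dimethylsilane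
Conditions: K2CO3, DMF, 70 °C
Reagents that add atoms: none
Why: Carbonate converts trichloroethylene into dichloroacetylene in the flask, and anti addition of the phenoxide across it should give the (E)-1,2-dichlorovinyl ether (the established aryl dichlorovinyl ether synthesis).

Step 8
Reactants: 10 {[3-(benzyloxy)-4-chloro-2-{[(E)-1,2-dichloroethenyl]oxy}-5-methoxyphenyl]methoxy}(tert-butyl)dimethylsilane
Product: 13 3-[2-(benzyloxy)-6-({[tert-butyl(dimethyl)silyl]oxy}methyl)-3-chloro-4-methoxyphenoxy]prop-2-yn-1-ol, via chloroethynyl ether 11 (not isolated), via lithium aryloxyacetylide 12 (not isolated)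
Conditions: n-BuLi (2.5 equiv), THF, −78 °C; (CH2O)n, −78 °C to rt; aq NH4Cl
Reagents that add atoms: formaldehyde (as paraformaldehyde), C=O
Why: Deprotonation of the vinyl CH with loss of LiCl gives the chloroalkyne, chlorine–lithium exchange gives the lithium aryloxyacetylide, and 1,2-addition to formaldehyde installs the hydroxymethyl group (dichlorovinyl ether route to ynol ethers); at −78 °C this sequence should outpace metalation of the chloroarene.

Step 9
Reactants: 13 3-[2-(benzyloxy)-6-({[tert-butyl(dimethyl)silyl]oxy}methyl)-3-chloro-4-methoxyphenoxy]prop-2-yn-1-ol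
Product: 14 tert-butyl({3-[2-(benzyloxy)-6-({[tert-butyl(dimethyl)silyl]oxy}methyl)-3-chloro-4-methoxyphenoxy]prop-2-yn-1-yl}oxy)dimethylsilane
Conditions: TBSCl, imidazole, DMF, 0 °C to rt
Reagents that add atoms: tert-butyldimethylsilyl chloride, CC(C)(C)[Si](C)(C)Cl
Why: Silylation of the primary propargylic alcohol under non-acidic imidazole conditions should spare the acid-sensitive ynol ether and removes the hydroxyl that would otherwise trap a ketene.

Step 10
Reactants: 15 propyne; 16 trichloroacetyl chloride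
Product: 17 4,4-dichloro-3-methylcyclobut-2-en-1-one
Conditions: Zn–Cu couple, Et2O/DME, rt (propyne condensed in)
Reagents that add atoms: none
Why: Zinc dechlorination generates dichloroketene, whose [2+2] cycloaddition with the terminal alkyne joins the alkyne CH carbon to the ketene carbonyl carbon and so places the methyl group at C3.

Step 11
Reactants: 17 4,4-dichloro-3-methylcyclobut-2-en-1-one
Product: 18 3-methylcyclobut-2-en-1-one
Conditions: Zn dust, AcOH, TMEDA, EtOH, 0 °C to rt
Reagents that add atoms: none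
Why: Reductive dehalogenation of the α,α-dichloroketone by zinc in amine-buffered acetic acid should remove both chlorines without isomerising or opening the sensitive cyclobutenone.

Step 12
Reactants: 14 tert-butyl({3-[2-(benzyloxy)-6-({[tert-butyl(dimethyl)silyl]oxy}methyl)-3-chloro-4-methoxyphenoxy]prop-2-yn-1-yl}oxy)dimethylsilane; 18 3-methylcyclobut-2-en-1-one
Product: 23 3-[2-(benzyloxy)-6-({[tert-butyl(dimethyl)silyl]oxy}methyl)-3-chloro-4-methoxyphenoxy]-2-({[tert-butyl(dimethyl)silyl]oxy}methyl)-5-methylphenol, via vinylketene 19 (not isolated), via isopropenylcyclobutenone 20 (not isolated), via dienylketene 21 (not isolated), via cyclohexadienone 22 (not isolated)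
Conditions: 18 (2–3 equiv), toluene, 80 °C then 110 °C, sealed tube; then K2CO3, MeOH, rt
Reagents that add atoms: none
Why: Heating opens 18 by four-electron electrocyclic ring opening to vinylketene 19, whose carbonyl carbon is attacked by the oxygen-remote carbon of 14 in a ketene–alkyne [2+2] cycloaddition that forms C6'–C1' and C2'–C3' and gives cyclobutenone 20. A second four-electron opening gives dienylketene 21, and ring B closes by thermal disrotatory six-electron electrocyclization (C5'–C6') to dienone 22, which tautomerises to the phenol. The closest known reaction is the Danheiser benzannulation of cyclobutenones with alkoxy- and siloxyalkynes; an aryl ynol ether has no β-hydrogen for retro-ene loss of ketene and should therefore tolerate the temperature. No stereocentre is created. The selectivity needed is the regiochemistry of the [2+2] step, which the oxygen-polarised triple bond secures: the carbon bearing CH2OTBS is the nucleophilic terminus, so OH, CH2OTBS, O-aryl, H, CH3 and H are placed around the new ring in the order of the target. The closing basic methanolysis should return any product phenol that was acylated by excess vinylketene.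

Step 13
Reactants: 23 3-[2-(benzyloxy)-6-({[tert-butyl(dimethyl)silyl]oxy}methyl)-3-chloro-4-methoxyphenoxy]-2-({[tert-butyl(dimethyl)silyl]oxy}methyl)-5-methylphenol
Product: 24 3-[2-(benzyloxy)-3-chloro-6-(hydroxymethyl)-4-methoxyphenoxy]-2-(hydroxymethyl)-5-methylphenol
Conditions: Bu4NF (3 equiv), THF, 0 °C to rt; water work-up
Reagents that add atoms: none
Why: Fluoride-mediated desilylation should cleave both primary silyl ethers in one operation while the benzyl ether, diaryl ether and aryl chloride are inert.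

Step 14
Reactants: 24 3-[2-(benzyloxy)-3-chloro-6-(hydroxymethyl)-4-methoxyphenoxy]-2-(hydroxymethyl)-5-methylphenol
Product: 25 3-(benzyloxy)-4-chloro-2-(2-formyl-3-hydroxy-5-methylphenoxy)-5-methoxybenzaldehyde
Conditions: activated MnO2 (excess), CH2Cl2, rt
Reagents that add atoms: none
Why: Activated MnO2 oxidises benzylic alcohols selectively to aldehydes and stops there, and the ring B aldehyde is stabilised by a hydrogen bond to the neighbouring phenol.

Step 15
Reactants: 25 3-(benzyloxy)-4-chloro-2-(2-formyl-3-hydroxy-5-methylphenoxy)-5-methoxybenzaldehyde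
Product: 26 3-(benzyloxy)-2-(2-carboxy-3-hydroxy-5-methylphenoxy)-4-chloro-5-methoxybenzoic acid
Conditions: NaClO2, NaH2PO4, 2-methyl-2-butene (large excess), t-BuOH/THF/H2O, 0 °C to rt
Reagents that add atoms: sodium chlorite, [Na+].[O-]Cl=O
Why: The Pinnick oxidation converts both aryl aldehydes into carboxylic acids under buffered conditions, with 2-methyl-2-butene intercepting the hypochlorous acid that could otherwise chlorinate the phenol ring.

Step 16
Reactants: 26 3-(benzyloxy)-2-(2-carboxy-3-hydroxy-5-methylphenoxy)-4-chloro-5-methoxybenzoic acid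
Product: 27 2-(2-carboxy-3-hydroxy-5-methylphenoxy)-4-chloro-3-hydroxy-5-methoxybenzoic acid
Conditions: BCl3 (5 equiv), pentamethylbenzene, CH2Cl2, −78 °C; aqueous quench
Reagents that add atoms: none
Why: Lewis acid debenzylation with BCl3 and pentamethylbenzene as benzyl cation scavenger should cleave the aryl benzyl ether at low temperature, sparing the aryl chloride (which hydrogenolysis would endanger) and the methyl ether, which is not ortho to a carbonyl.

**Compound list**

1 | 3-chloro-2,4-dihydroxybenzaldehyde | O=Cc1ccc(O)c(Cl)c1O | starting material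
2 | 3-chloro-2-hydroxy-4-methoxybenzaldehyde | COc1ccc(C=O)c(O)c1Cl | intermediate
3 | 2-(benzyloxy)-3-chloro-4-methoxybenzaldehyde | COc1ccc(C=O)c(OCc2ccccc2)c1Cl | intermediate
4 | 2-(benzyloxy)-3-chloro-4-methoxyphenyl formate | COc1ccc(OC=O)c(OCc2ccccc2)c1Cl | intermediate
5 | 2-(benzyloxy)-3-chloro-4-methoxyphenol | COc1ccc(O)c(OCc2ccccc2)c1Cl | intermediate
6 | 3-(benzyloxy)-4-chloro-2-hydroxy-5-methoxybenzaldehyde | COc1cc(C=O)c(O)c(OCc2ccccc2)c1Cl | intermediate
7 | 2-(benzyloxy)-3-chloro-6-(hydroxymethyl)-4-methoxyphenol | COc1cc(CO)c(O)c(OCc2ccccc2)c1Cl | intermediate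
8 | 2-(benzyloxy)-6-({[tert-butyl(dimethyl)silyl]oxy}methyl)-3-chloro-4-methoxyphenol | COc1cc(CO[Si](C)(C)C(C)(C)C)c(O)c(OCc2ccccc2)c1Cl | intermediate
9 | trichloroethylene | ClC=C(Cl)Cl | starting material
10 | {[3-(benzyloxy)-4-chloro-2-{[(E)-1,2-dichloroethenyl]oxy}-5-methoxyphenyl]methoxy}(tert-butyl)dimethylsilane | COc1cc(CO[Si](C)(C)C(C)(C)C)c(O/C(Cl)=C\Cl)c(OCc2ccccc2)c1Cl | intermediate
11 | {[3-(benzyloxy)-4-chloro-2-[(chloroethynyl)oxy]-5-methoxyphenyl]methoxy}(tert-butyl)dimethylsilane | COc1cc(CO[Si](C)(C)C(C)(C)C)c(OC#CCl)c(OCc2ccccc2)c1Cl | intermediate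
12 | lithium 2-[2-(benzyloxy)-6-({[tert-butyl(dimethyl)silyl]oxy}methyl)-3-chloro-4-methoxyphenoxy]ethyn-1-ide | COc1cc(CO[Si](C)(C)C(C)(C)C)c(OC#C[Li])c(OCc2ccccc2)c1Cl | intermediate
13 | 3-[2-(benzyloxy)-6-({[tert-butyl(dimethyl)silyl]oxy}methyl)-3-chloro-4-methoxyphenoxy]prop-2-yn-1-ol | COc1cc(CO[Si](C)(C)C(C)(C)C)c(OC#CCO)c(OCc2ccccc2)c1Cl | intermediate
14 | tert-butyl({3-[2-(benzyloxy)-6-({[tert-butyl(dimethyl)silyl]oxy}methyl)-3-chloro-4-methoxyphenoxy]prop-2-yn-1-yl}oxy)dimethylsilane | CC(C)(C)[Si](C)(C)OCC#COc1c(CO[Si](C)(C)C(C)(C)C)cc(OC)c(Cl)c1OCc1ccccc1 | intermediate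
15 | propyne | CC#C | starting material
16 | trichloroacetyl chloride | O=C(Cl)C(Cl)(Cl)Cl | starting material
17 | 4,4-dichloro-3-methylcyclobut-2-en-1-one | CC1=CC(=O)C1(Cl)Cl | intermediate
18 | 3-methylcyclobut-2-en-1-one | CC1=CC(=O)C1 | intermediate
19 | 3-methylbuta-1,3-dien-1-one | C=C(C)C=C=O | intermediate
20 | 3-[2-(benzyloxy)-6-({[tert-butyl(dimethyl)silyl]oxy}methyl)-3-chloro-4-methoxyphenoxy]-2-({[tert-butyl(dimethyl)silyl]oxy}methyl)-4-(prop-1-en-2-yl)cyclobut-2-en-1-one (racemic) | C=C(C)C1C(=O)C(CO[Si](C)(C)C(C)(C)C)=C1Oc1c(CO[Si](C)(C)C(C)(C)C)cc(OC)c(Cl)c1OCc1ccccc1 | intermediate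
21 | (3E)-3-[2-(benzyloxy)-6-({[tert-butyl(dimethyl)silyl]oxy}methyl)-3-chloro-4-methoxyphenoxy]-2-({[tert-butyl(dimethyl)silyl]oxy}methyl)-5-methylhexa-1,3,5-trien-1-one | C=C(C)/C=C(Oc1c(CO[Si](C)(C)C(C)(C)C)cc(OC)c(Cl)c1OCc1ccccc1)\C(CO[Si](C)(C)C(C)(C)C)=C=O | intermediate
22 | 3-[2-(benzyloxy)-6-({[tert-butyl(dimethyl)silyl]oxy}methyl)-3-chloro-4-methoxyphenoxy]-2-({[tert-butyl(dimethyl)silyl]oxy}methyl)-5-methylcyclohexa-2,4-dien-1-one | CC1=CC(Oc2c(CO[Si](C)(C)C(C)(C)C)cc(OC)c(Cl)c2OCc2ccccc2)=C(CO[Si](C)(C)C(C)(C)C)C(=O)C1 | intermediate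
23 | 3-[2-(benzyloxy)-6-({[tert-butyl(dimethyl)silyl]oxy}methyl)-3-chloro-4-methoxyphenoxy]-2-({[tert-butyl(dimethyl)silyl]oxy}methyl)-5-methylphenol | Cc1cc(O)c(CO[Si](C)(C)C(C)(C)C)c(Oc2c(CO[Si](C)(C)C(C)(C)C)cc(OC)c(Cl)c2OCc2ccccc2)c1 | intermediate
24 | 3-[2-(benzyloxy)-3-chloro-6-(hydroxymethyl)-4-methoxyphenoxy]-2-(hydroxymethyl)-5-methylphenol | Cc1cc(O)c(CO)c(Oc2c(CO)cc(OC)c(Cl)c2OCc2ccccc2)c1 | intermediate
25 | 3-(benzyloxy)-4-chloro-2-(2-formyl-3-hydroxy-5-methylphenoxy)-5-methoxybenzaldehyde | Cc1cc(O)c(C=O)c(Oc2c(C=O)cc(OC)c(Cl)c2OCc2ccccc2)c1 | intermediate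
26 | 3-(benzyloxy)-2-(2-carboxy-3-hydroxy-5-methylphenoxy)-4-chloro-5-methoxybenzoic acid | Cc1cc(O)c(C(=O)O)c(Oc2c(C(=O)O)cc(OC)c(Cl)c2OCc2ccccc2)c1 | intermediate
27 | 2-(2-carboxy-3-hydroxy-5-methylphenoxy)-4-chloro-3-hydroxy-5-methoxybenzoic acid | COc1cc(C(=O)O)c(Oc2cc(C)cc(O)c2C(=O)O)c(O)c1Cl | target

**Step count**

Total steps: 16. Longest linear sequence: 14 (steps 1–9 and 12–16); steps 10 and 11 form the short branch to the cyclobutenone.

**Steps most likely to fail**

Step 12 (benzannulation). The ketene–alkyne cycloaddition may be slow for a hindered and only moderately electron-rich aryloxyalkyne. The volatile cyclobutenone would then be consumed by self-condensation and vinylketene dimerisation before it is trapped. The fallback sets out from 14 and comes back at 23, and it generates the same vinylketene 19 at room temperature by photochemical Wolff rearrangement instead of thermal ring opening. 3-Methylbut-3-en-2-one is trifluoroacetylated at its methyl group (LiHMDS, CF3CO2CH2CF3, THF, −78 °C) to 1,1,1-trifluoro-5-methylhex-5-ene-2,4-dione F1. Detrifluoroacetylative diazo transfer (MsN3, Et3N, H2O, MeCN) should then give 1-diazo-3-methylbut-3-en-2-one F2. Irradiation of F2 with 14 (300 nm, ClCH2CH2Cl, rt) keeps the ketene concentration low, and subsequent heating to 80–110 °C should carry 20 through 21 and 22 to 23.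

Step 8 (alkynyl ether formation and hydroxymethylation). Competing metalation or chlorine–lithium exchange on the chlorinated ring, incomplete capture of the acetylide by slowly depolymerising paraformaldehyde, and hydration of the ynol ether on work-up could all erode this step. The fallback sets out from phenol 8 and comes back at 14, bypassing steps 7–9 and avoiding organolithium reagents. Dibromo-olefination of (tert-butyldimethylsilyloxy)acetaldehyde (CBr4, PPh3, CH2Cl2, 0 °C) gives tert-butyl[(3,3-dibromoprop-2-en-1-yl)oxy]dimethylsilane F3. Copper-catalysed coupling of 8 with F3 (CuI, 2,2'-bipyridine, K3PO4, toluene, 110 °C) should replace the less hindered bromide and give {[(2Z)-3-[2-(benzyloxy)-6-({[tert-butyl(dimethyl)silyl]oxy}methyl)-3-chloro-4-methoxyphenoxy]-3-bromoprop-2-en-1-yl]oxy}(tert-butyl)dimethylsilane F4. Anti elimination of HBr from F4 with KOt-Bu in THF should then deliver 14.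

Step 15 (chlorite oxidation beside a free phenol). Electrophilic chlorination or oxidative degradation of the electron-rich ring B phenol may compete if hypochlorous acid is not scavenged fast enough, and step 14 carries a related risk of phenol oxidation. The fallback sets out from 23 and comes back at 27, and it masks the phenol before any oxidation. Benzylation of 23 (BnBr, K2CO3, DMF) gives tert-butyl({2-(benzyloxy)-6-[2-(benzyloxy)-6-({[tert-butyl(dimethyl)silyl]oxy}methyl)-3-chloro-4-methoxyphenoxy]-4-methylphenyl}methoxy)dimethylsilane F5. Desilylation (Bu4NF, THF) gives {2-(benzyloxy)-6-[2-(benzyloxy)-3-chloro-6-(hydroxymethyl)-4-methoxyphenoxy]-4-methylphenyl}methanol F6. Chlorine-free nitroxyl oxidation of both alcohols (TEMPO cat., PhI(OAc)2, MeCN/H2O) should give 3-(benzyloxy)-2-[3-(benzyloxy)-2-carboxy-5-methylphenoxy]-4-chloro-5-methoxybenzoic acid F7. BCl3 with pentamethylbenzene then removes both benzyl ethers to give 27.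

**Further compounds**

F1 | step 12 | 1,1,1-trifluoro-5-methylhex-5-ene-2,4-dione | C=C(C)C(=O)CC(=O)C(F)(F)F
F2 | step 12 | 1-diazo-3-methylbut-3-en-2-one | C=C(C)C(=O)C=[N+]=[N-]
F3 | step 8 | tert-butyl[(3,3-dibromoprop-2-en-1-yl)oxy]dimethylsilane | CC(C)(C)[Si](C)(C)OCC=C(Br)Br
F4 | step 8 | {[(2Z)-3-[2-(benzyloxy)-6-({[tert-butyl(dimethyl)silyl]oxy}methyl)-3-chloro-4-methoxyphenoxy]-3-bromoprop-2-en-1-yl]oxy}(tert-butyl)dimethylsilane | CC(C)(C)[Si](C)(C)OC/C=C(\Br)Oc1c(CO[Si](C)(C)C(C)(C)C)cc(OC)c(Cl)c1OCc1ccccc1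
F5 | step 15 | tert-butyl({2-(benzyloxy)-6-[2-(benzyloxy)-6-({[tert-butyl(dimethyl)silyl]oxy}methyl)-3-chloro-4-methoxyphenoxy]-4-methylphenyl}methoxy)dimethylsilane | Cc1cc(OCc2ccccc2)c(CO[Si](C)(C)C(C)(C)C)c(Oc2c(CO[Si](C)(C)C(C)(C)C)cc(OC)c(Cl)c2OCc2ccccc2)c1
F6 | step 15 | {2-(benzyloxy)-6-[2-(benzyloxy)-3-chloro-6-(hydroxymethyl)-4-methoxyphenoxy]-4-methylphenyl}methanol | Cc1cc(OCc2ccccc2)c(CO)c(Oc2c(CO)cc(OC)c(Cl)c2OCc2ccccc2)c1
F7 | step 15 | 3-(benzyloxy)-2-[3-(benzyloxy)-2-carboxy-5-methylphenoxy]-4-chloro-5-methoxybenzoic acid | Cc1cc(OCc2ccccc2)c(C(=O)O)c(Oc2c(C(=O)O)cc(OC)c(Cl)c2OCc2ccccc2)c1
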